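**Retrosynthetic overview**
1. Target 17 ⇐ global O‑demethylation of pentamethyl ether 16.
2. Ring A is formed last, de novo, on the oxygen of the B–C phenol: aryloxyacetate 9 + methyl acetoacetate dianion (intermolecular Claisen condensation, the key C–C bond) → 3,5‑dioxo ester 12 → pyrone 14 → methoxide ring‑opening and intramolecular Claisen closure to the phloroglucinol ring.
3. B–C phenol 7 ⇐ Dakin oxidation of aldehyde 5 ⇐ Ullmann ether coupling of phenol 3 (ring C, Br already in place) with 4‑bromo‑3,5‑dimethoxybenzaldehyde 4 (ring B).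
4. Phenol 3 ⇐ Ir‑catalysed C–H borylation and oxidation of 2‑bromo‑1,3‑dimethoxybenzene 1.
5. Ring order: rings C and B are bought as arenes and joined first; ring A is built last.

Assumption: the target has no stereocentre and is achiral, so no stereocontrol is needed; compounds 1, 4, 8 and 10 are taken as commercial.

**Step 1**
Reactants: 1 2‑bromo‑1,3‑dimethoxybenzene
Product: 2 2‑(4‑bromo‑3,5‑dimethoxyphenyl)‑4,4,5,5‑tetramethyl‑1,3,2‑dioxaborolane
Conditions: [Ir(OMe)(cod)]2 (1.5 mol%), dtbpy (3 mol%), B2pin2 (1.0 equiv), THF, 80 °C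
Reagents that add atoms: bis(pinacolato)diboron, CC1(C)OB(OC1(C)C)B1OC(C)(C)C(C)(C)O1
Why: Iridium‑catalysed aromatic C–H borylation is sterically controlled, so only C5 (the one C–H with no ortho substituent) reacts and the Ar–Br is untouched.

**Step 2**
Reactants: 2 2‑(4‑bromo‑3,5‑dimethoxyphenyl)‑4,4,5,5‑tetramethyl‑1,3,2‑dioxaborolane
Product: 3 4‑bromo‑3,5‑dimethoxyphenol
Conditions: 30% aq. H2O2, NaOH, THF, 0 °C → rt; then aq. HCl
Reagents that add atoms: hydrogen peroxide, OO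
Why: Boronate oxidation (1,2‑aryl shift from boron to oxygen in the hydroperoxide ate complex) gives the phenol at the same carbon and does not affect Ar–Br.

**Step 3**
Reactants: 3 4‑bromo‑3,5‑dimethoxyphenol; 4 4‑bromo‑3,5‑dimethoxybenzaldehyde
Product: 5 4‑(4‑bromo‑3,5‑dimethoxyphenoxy)‑3,5‑dimethoxybenzaldehyde
Conditions: CuI (10 mol%), picolinic acid (20 mol%), K3PO4 (2 equiv), DMSO, 90–105 °C, Ar; 4 in slight excess (1.2 equiv)
Reagents that add atoms: none
Why: Ullmann diaryl ether coupling; the C–Br of 4 is activated by the para‑formyl group while the C–Br of phenoxide 3 is deactivated by the para‑oxido group, so only the cross‑coupling occurs, and the picolinic acid ligand system tolerates di‑ortho‑substituted aryl halides.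

**Step 4**
Reactants: 5 4‑(4‑bromo‑3,5‑dimethoxyphenoxy)‑3,5‑dimethoxybenzaldehyde
Product: 7 4‑(4‑bromo‑3,5‑dimethoxyphenoxy)‑3,5‑dimethoxyphenol, via aryl formate 6 (not isolated)
Conditions: mCPBA (1.3 equiv), CH2Cl2, 0 °C → rt; then K2CO3 (cat.), MeOH, rt
Reagents that add atoms: mCPBA (3‑chloroperoxybenzoic acid), OOC(=O)c1cccc(Cl)c1
Why: Dakin‑type Baeyer–Villiger oxidation; the 3,4,5‑trioxygenated aryl group migrates in preference to hydrogen (as in 3,4,5‑trimethoxybenzaldehyde), and the formate is removed by methanolysis.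

**Step 5**
Reactants: 7 4‑(4‑bromo‑3,5‑dimethoxyphenoxy)‑3,5‑dimethoxyphenol; 8 methyl bromoacetate
Product: 9 methyl 2‑[4‑(4‑bromo‑3,5‑dimethoxyphenoxy)‑3,5‑dimethoxyphenoxy]acetate
Conditions: K2CO3, acetone, reflux
Reagents that add atoms: none
Why: Williamson ether synthesis (SN2 of the unhindered phenoxide on the α‑bromo ester).

**Step 6**
Reactants: 9 methyl 2‑[4‑(4‑bromo‑3,5‑dimethoxyphenoxy)‑3,5‑dimethoxyphenoxy]acetate; 10 methyl acetoacetate
Product: 12 methyl 6‑[4‑(4‑bromo‑3,5‑dimethoxyphenoxy)‑3,5‑dimethoxyphenoxy]‑3,5‑dioxohexanoate, via methyl acetoacetate dianion 11 (not isolated)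
Conditions: 10 (2.2 equiv), NaH, THF, 0 °C; n‑BuLi (0.98 equiv per 10), 0 °C; then 9, −78 → 0 °C; aq. HCl quench
Reagents that add atoms: none
Why: Crossed Claisen condensation of a β‑keto ester dianion (Huckin–Weiler); the γ‑carbanion is the most nucleophilic site and acylates on the inductively activated α‑aryloxy ester, and all n‑BuLi is consumed before 9 is added so the Ar–Br is safe.

**Step 7**
Reactants: 12 methyl 6‑[4‑(4‑bromo‑3,5‑dimethoxyphenoxy)‑3,5‑dimethoxyphenoxy]‑3,5‑dioxohexanoate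
Product: 13 6‑{[4‑(4‑bromo‑3,5‑dimethoxyphenoxy)‑3,5‑dimethoxyphenoxy]methyl}‑4‑hydroxy‑2H‑pyran‑2‑one
Conditions: DBU (2 equiv), toluene, 80 °C; aq. HCl wash
Reagents that add atoms: none
Why: Base‑promoted lactonisation (intramolecular O‑acylation of the C5 enol on the methyl ester) is the standard cyclisation of 3,5‑dioxo esters to 4‑hydroxy‑2‑pyrones.

**Step 8**
Reactants: 13 6‑{[4‑(4‑bromo‑3,5‑dimethoxyphenoxy)‑3,5‑dimethoxyphenoxy]methyl}‑4‑hydroxy‑2H‑pyran‑2‑one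
Product: 14 6‑{[4‑(4‑bromo‑3,5‑dimethoxyphenoxy)‑3,5‑dimethoxyphenoxy]methyl}‑4‑methoxy‑2H‑pyran‑2‑one
Conditions: Me2SO4 (1.2 equiv), K2CO3, acetone, reflux
Reagents that add atoms: dimethyl sulfate, COS(=O)(=O)OC
Why: O‑alkylation of the vinylogous acid gives the 4‑methoxy‑2‑pyrone, which blocks enolisation between the carbonyls in the next step.

**Step 9**
Reactants: 14 6‑{[4‑(4‑bromo‑3,5‑dimethoxyphenoxy)‑3,5‑dimethoxyphenoxy]methyl}‑4‑methoxy‑2H‑pyran‑2‑one
Product: 16 2‑[4‑(4‑bromo‑3,5‑dimethoxyphenoxy)‑3,5‑dimethoxyphenoxy]‑5‑methoxybenzene‑1,3‑diol, via ring‑opened methoxy‑enoate ester 15 (not isolated)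
Conditions: NaOMe (5 equiv), degassed MeOH, sealed tube, 150 °C (up to 185 °C if slow), Ar; then aq. HCl
Reagents that add atoms: none
Why: Methoxide opens the lactone to the (E)‑3‑methoxy‑5‑oxohex‑2‑enoate 15, whose ester and keto chain are held cis; the α‑aryloxy ketone enolate (C6) then closes on the ester in an intramolecular Claisen (Dieckmann‑type) condensation, expelling methoxide, and tautomerisation to the arene makes this pyrone‑to‑phloroglucinol rearrangement irreversible.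

**Step 10**
Reactants: 16 2‑[4‑(4‑bromo‑3,5‑dimethoxyphenoxy)‑3,5‑dimethoxyphenoxy]‑5‑methoxybenzene‑1,3‑diol
Product: 17 2‑[4‑(4‑bromo‑3,5‑dihydroxyphenoxy)‑3,5‑dihydroxyphenoxy]benzene‑1,3,5‑triol
Conditions: BBr3 (12 equiv), CH2Cl2, −78 °C → rt; cold water quench; Sephadex LH‑20 or RP‑HPLC under Ar
Reagents that add atoms: none
Why: Lewis‑acid ether cleavage; BBr3 cleaves all five aryl methyl ethers by SN2 at methyl, while the diaryl ether bonds and the Ar–Br are inert.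

**Compound list**
1 | 2‑bromo‑1,3‑dimethoxybenzene | COc1cccc(OC)c1Br | starting material
2 | 2‑(4‑bromo‑3,5‑dimethoxyphenyl)‑4,4,5,5‑tetramethyl‑1,3,2‑dioxaborolane | COc1cc(cc(OC)c1Br)B1OC(C)(C)C(C)(C)O1 | intermediate
3 | 4‑bromo‑3,5‑dimethoxyphenol | COc1cc(O)cc(OC)c1Br | intermediate
4 | 4‑bromo‑3,5‑dimethoxybenzaldehyde | COc1cc(C=O)cc(OC)c1Br | starting material
5 | 4‑(4‑bromo‑3,5‑dimethoxyphenoxy)‑3,5‑dimethoxybenzaldehyde | COc1cc(C=O)cc(OC)c1Oc1cc(OC)c(Br)c(OC)c1 | intermediate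
6 | 4‑(4‑bromo‑3,5‑dimethoxyphenoxy)‑3,5‑dimethoxyphenyl formate (not isolated) | COc1cc(OC=O)cc(OC)c1Oc1cc(OC)c(Br)c(OC)c1 | intermediate
7 | 4‑(4‑bromo‑3,5‑dimethoxyphenoxy)‑3,5‑dimethoxyphenol | COc1cc(O)cc(OC)c1Oc1cc(OC)c(Br)c(OC)c1 | intermediate
8 | methyl bromoacetate | COC(=O)CBr | starting material
9 | methyl 2‑[4‑(4‑bromo‑3,5‑dimethoxyphenoxy)‑3,5‑dimethoxyphenoxy]acetate | COC(=O)COc1cc(OC)c(Oc2cc(OC)c(Br)c(OC)c2)c(OC)c1 | intermediate
10 | methyl acetoacetate | COC(=O)CC(C)=O | starting material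
11 | methyl acetoacetate dianion, sodium lithium salt (not isolated) | COC([O-])=CC(=C)[O-].[Na+].[Li+] | intermediate
12 | methyl 6‑[4‑(4‑bromo‑3,5‑dimethoxyphenoxy)‑3,5‑dimethoxyphenoxy]‑3,5‑dioxohexanoate | COC(=O)CC(=O)CC(=O)COc1cc(OC)c(Oc2cc(OC)c(Br)c(OC)c2)c(OC)c1 | intermediate
13 | 6‑{[4‑(4‑bromo‑3,5‑dimethoxyphenoxy)‑3,5‑dimethoxyphenoxy]methyl}‑4‑hydroxy‑2H‑pyran‑2‑one | O=C1C=C(O)C=C(COc2cc(OC)c(Oc3cc(OC)c(Br)c(OC)c3)c(OC)c2)O1 | intermediate
14 | 6‑{[4‑(4‑bromo‑3,5‑dimethoxyphenoxy)‑3,5‑dimethoxyphenoxy]methyl}‑4‑methoxy‑2H‑pyran‑2‑one | COC1=CC(=O)OC(COc2cc(OC)c(Oc3cc(OC)c(Br)c(OC)c3)c(OC)c2)=C1 | intermediate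
15 | methyl (2E)‑6‑[4‑(4‑bromo‑3,5‑dimethoxyphenoxy)‑3,5‑dimethoxyphenoxy]‑3‑methoxy‑5‑oxohex‑2‑enoate (not isolated) | COC(=O)/C=C(/OC)CC(=O)COc1cc(OC)c(Oc2cc(OC)c(Br)c(OC)c2)c(OC)c1 | intermediate
16 | 2‑[4‑(4‑bromo‑3,5‑dimethoxyphenoxy)‑3,5‑dimethoxyphenoxy]‑5‑methoxybenzene‑1,3‑diol | COc1cc(O)c(Oc2cc(OC)c(Oc3cc(OC)c(Br)c(OC)c3)c(OC)c2)c(O)c1 | intermediate
17 | 2‑[4‑(4‑bromo‑3,5‑dihydroxyphenoxy)‑3,5‑dihydroxyphenoxy]benzene‑1,3,5‑triol | Oc1cc(O)c(Oc2cc(O)c(Oc3cc(O)c(Br)c(O)c3)c(O)c2)c(O)c1 | target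

**Totals**
Total step count: 10. Longest linear sequence: 10 steps (1 → 17); compounds 4, 8 and 10 enter as commercial materials.

**Three steps most likely to fail**

Step 9 (pyrone to phloroglucinol rearrangement). The hot methoxide conditions can cause retro‑Claisen cleavage of 15 or stop at the open‑chain stage. The fallback sets out from phenol 7 and forms the A–B ether by coupling instead of ring construction. Phenol 7 is coupled with commercial 2‑iodo‑1,3,5‑trimethoxybenzene (COc1cc(OC)c(I)c(OC)c1) under CuI, picolinic acid, K3PO4 in DMSO at 90 °C; the aryl iodide reacts ahead of the hindered, electron‑rich Ar–Br. This gives 2‑[4‑(4‑bromo‑3,5‑dimethoxyphenoxy)‑3,5‑dimethoxyphenoxy]‑1,3,5‑trimethoxybenzene F4, which BBr3 in CH2Cl2 demethylates sevenfold. The fallback comes back to the route at target 17.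

Step 3 (Ullmann coupling of a di‑ortho‑methoxy aryl bromide). The hindered bromide may couple slowly, or the aldehyde may suffer. The fallback sets out from boronate 2 and reverses the polarity of the coupling. The pinacol ester is cleaved with NaIO4 and NH4OAc in acetone–water to (4‑bromo‑3,5‑dimethoxyphenyl)boronic acid F1. F1 is coupled with commercial syringaldehyde (4‑hydroxy‑3,5‑dimethoxybenzaldehyde, COc1cc(C=O)cc(OC)c1O) under Chan–Lam–Evans conditions (Cu(OAc)2, pyridine, 4 Å MS, air, CH2Cl2, rt). These room‑temperature conditions arylate 2,6‑disubstituted phenols and leave Ar–Br alone. The fallback comes back to the route at aldehyde 5.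

Step 6 (Claisen condensation on an enolisable ester). The dianion may deprotonate 9 instead of acylating. The fallback sets out from ester 9 and uses an acylketene route. Ester 9 is converted with MeNHOMe·HCl and i‑PrMgCl (THF, −20 °C) into 2‑[4‑(4‑bromo‑3,5‑dimethoxyphenoxy)‑3,5‑dimethoxyphenoxy]‑N‑methoxy‑N‑methylacetamide F2. F2 acylates the lithium dienolate of commercial 2,2,6‑trimethyl‑4H‑1,3‑dioxin‑4‑one (LiHMDS, THF, −78 °C) to give 6‑{3‑[4‑(4‑bromo‑3,5‑dimethoxyphenoxy)‑3,5‑dimethoxyphenoxy]‑2‑oxopropyl}‑2,2‑dimethyl‑4H‑1,3‑dioxin‑4‑one F3. Heating F3 in toluene at 110 °C releases the acylketene, which is trapped by the enol oxygen. The fallback comes back to the route at pyrone 13, bypassing 12.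

**Further compounds**
F1 | step 3 | (4‑bromo‑3,5‑dimethoxyphenyl)boronic acid | COc1cc(cc(OC)c1Br)B(O)O
F2 | step 6 | 2‑[4‑(4‑bromo‑3,5‑dimethoxyphenoxy)‑3,5‑dimethoxyphenoxy]‑N‑methoxy‑N‑methylacetamide | CON(C)C(=O)COc1cc(OC)c(Oc2cc(OC)c(Br)c(OC)c2)c(OC)c1
F3 | step 6 | 6‑{3‑[4‑(4‑bromo‑3,5‑dimethoxyphenoxy)‑3,5‑dimethoxyphenoxy]‑2‑oxopropyl}‑2,2‑dimethyl‑4H‑1,3‑dioxin‑4‑one | CC1(C)OC(=O)C=C(CC(=O)COc2cc(OC)c(Oc3cc(OC)c(Br)c(OC)c3)c(OC)c2)O1
F4 | step 9 | 2‑[4‑(4‑bromo‑3,5‑dimethoxyphenoxy)‑3,5‑dimethoxyphenoxy]‑1,3,5‑trimethoxybenzene | COc1cc(OC)c(Oc2cc(OC)c(Oc3cc(OC)c(Br)c(OC)c3)c(OC)c2)c(OC)c1
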